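Two yields and one comparison are asked of us.

| flask | substrate | coupling partner | free catalyst | remark | time |
|---|---|---|---|---|---|
| west | 0.20 M | 0.36 M | 22 mM | run made earlier |  |
| north-east | 0.20 M | 0.36 M | 30 mM | run made earlier |  |
| south | 0.20 M | 0.36 M | 41 mM | run made earlier |  |
| east | 0.16 M | 0.36 M | 40 mM | run made earlier |  |
| alpha | 0.20 M | 0.360 M | 40 mM |  | 80 min |
| gamma | 0.10 M | 0.360 M | 25 mM |  | 25 min |

- west (time / min: product / %): 15.0: 0.4; 30.0: 3.7; 50.0: 7.7; 60.0: 10.1; 80.0: 13.3
- north-east (time / min: product / %): 8.00: 0.1; 20.0: 2.8; 40.0: 7.5; 60.0: 13.2; 80.0: 18.8
- south (time / min: product / %): 8.00: 0.5; 20.0: 2.7; 40.0: 9.7; 60.0: 18.2; 80.0: 24.2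
- east (time / min: product / %): 15.0: 1.7; 30.0: 6.6; 50.0: 14.8; 60.0: 18.8; 80.0: 28.1

(scatter of a reading: 0.5 percentage points)

* the flask that ends with the higher amount of product, in percent of the substrate charged, or "neither" when 2 percentage points or less lies between them (alpha / gamma / neither)
* final product, as a percentage of the substrate charged, in alpha
* final product, as a percentage of the substrate charged, in gamma

- the numbers in the tables scatter by 0.5 percentage points (one standard deviation)

1. We count catalyst rounds. Let y be product in percent of substrate charged, s the substrate charge and c the catalyst charge. Then n = y·s/c is the turnover number, product formed per catalyst charged.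

2. Late end. Past the start the curves run straight. Slope times s/c gives w, the turnover frequency. South, read from 40.0 min to 80.0 min, gives 0.0177 /min. East, with less substrate, gives 0.0177 /min, the same within reading. So substrate and catalyst fold into n.

3. Early end. Each straight line, run back to zero product, meets the time axis at a lag τ: 13.2 min in south, 16.6 min in east.

4. Join the ends: n = w(t − τ). Alpha is nearly south, so its turnover number is 1.18, and y is 23.6%.

5. Gamma has less substrate than east, so we give it east's lag as the nearest reading. Then n is 0.148 and y is 3.71%. We commit to alpha.

6. Was one number enough? Not quite. The lags of south and east differ by 3.40 min, a gap we cannot resolve, because each lag rests on two readings with a scatter of 0.5 percentage points. With south's lag, gamma reckons to 5.20%. Gamma's n is also under one round and lower than alpha's, so gamma stands inside the start, where the joined line is weakest.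

The forecast gives alpha, with 24% for alpha and 5.5% for gamma, warns that “The lag uncertainty dominates this estimate”, and stands above our gamma.

The flask gives alpha: 24.5% in alpha, 3.42% in gamma.

    substrate + free catalyst → catalyst intermediate A (k = 0.00660 /M/s)
    coupling partner + catalyst intermediate A → catalyst intermediate B (k = 0.00220 /M/s)
    catalyst intermediate B ⇌ catalyst intermediate C (K = 0.390, k = 0.00530 /s)
    catalyst intermediate C → free catalyst + product (k = 0.00660 /s)
    2 catalyst intermediate B ⇌ resting dimer, settled at all times (K = 10.0 /M)

In rounds, alpha reached 1.22 against our 1.18, and gamma 0.137 against our 0.148. Gamma stands so low chiefly because of the time allowed: it holds 3.42% at 25 min, and the same flask left 250 min gives 69.5%. For alpha left until 3.0 h, our line reckons n = 2.95, so y = 59.0%, and that flask holds 55.1%.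

The readings stem from a simulated flask for substances that don't exist, noise included.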